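## Structural features

The target is a cis-fused bicyclo[4.4.0]decane. Locants used throughout, also in the names of intermediates (where "decal" means this bicycle): ring A = C1, C2, C3, C8, C9, C10; ring B = C3, C4, C5, C6, C7, C8; C11–C17 = the trienoic acid chain on C9 (C17 = carboxyl); C18–C20 = the 3-hydroxy-2-oxopropylidene unit on C10; α = the face of the ring-fusion hydrogens H3 and H8, β = the other face.

Ring A holds the trisubstituted C1(Me)=C2 alkene, conjugated with the exocyclic C10=C18 alkene and the C19 ketone (E, acyl syn to C9). Ring B is saturated.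

There are six stereocentres. C5 (Me α), C6 (OH β), C7 (Me α), C8 and C9 (chain α, H β) are contiguous, and C3 is bonded to C8. In the chair of ring B, 5-Me, 6-OH, 7-Me and the C8–C9 bond are equatorial and only C3–C2 is axial. On ring A the C9 chain is axial, the one position free of peri strain with 7-Me and of allylic strain with C18.

The chain is an (11E,13Z,15E)-trienoic acid with methyls on C12 and C14.

Fragile points are H9 (doubly allylic and γ to the ketone, so base would pull C10=C18 into the ring and conjugate the whole system), the α-hydroxy ketone and the 13Z alkene.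

The real difficulty is the cis ring fusion in the correct relation to the C5–C7 triad and to C9. An intramolecular Diels–Alder reaction reaches this relative configuration only through its cis-fused exo mode, which is normally the disfavoured one.

The key step exploits this feature: the oxygen-bearing C6 and the C1=C2 double bond are δ,ε-related through C5–C4–C3, the retron of an oxy-Cope rearrangement. Reconnecting C1–C6 and cutting C3–C4 folds the decalin into a bicyclo[2.2.2]octene. Its six-membered ring C1–C2–C3–C8–C7–C6, with methyl on C1 and the branch C9(C10)(=C11) on C8, is the ring of carvone.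

## Logic of the disconnections

29 from 28: only the two O–Si bonds are cut. Deprotection is placed last and is done with buffered acidic fluoride, because nothing basic may touch the finished dienone (H9).

28 from 27: the C10=C18 double bond and the C19 carbonyl are traced back to a C10–OH and a C18≡C19 triple bond (1,3-oxygen shift). This avoids olefinating a hindered, enolizable C10 ketone and leaves the alkene geometry to thermodynamics (the E isomer avoids the clash between the acyl group and 1-Me). The forward step must rearrange without ionising C10 and losing H9.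

27 from 26, and 26 from 24 + 25: the ester C–O bond, then the C14–C15 bond. The cut separates a small (Z)-iodoalkene from an acrylate that arrives with its E geometry, so no reduction or oxidation is needed on the polyene. The forward coupling must retain both geometries under neutral conditions.

24 from 20 + 21: the C10–C18 bond. C18–C20 enters as a three-carbon acetylide while C9 carries only an iodo-diene, not yet the trienoate, so H9 is still only moderately acidic. The addition must beat enolization.

20 from 19, 19 from 18, 18 from 17: the C10 oxidation level (ketone, alcohol, CH2) and the C13=C14 bond. C10 is oxygenated at the enal stage, where the side-chain alkene is electron-poor and inert to the allylic oxidant. The Z-iodoalkene is made before the ketone exists, so the basic ylide never meets an acidic H9.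

17 from 16: the C11=C12 bond, by a stabilised ylide on the C11 aldehyde. E geometry is required.

16 from 14, 14 from 12: the C11 aldehyde is traced to the exocyclic C9=C11 methylene by anti-Markovnikov hydration. C9 is then set by equilibration at the only stage where C10 is still CH2, so no β-elimination is possible. The equilibrium is driven by peri strain with 7-Me.

12 from 11, 11 from 10, 10 from 8: the O–Si bond, the C6–H bond and the C7–CH3 bond. Both reagents (hydride, methyl iodide) are required to approach ring B from its convex α face, anti to ring A.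

8 from 5 (key): the C3–C4 bond and the C5–CH3 bond are cut and C1–C6 is reconnected. Both decalin rings, the cis fusion, the position of C1=C2 and the C6 carbonyl collapse into one rigid bicyclo[2.2.2]octenol. The forward step needs the vinyl group syn to the etheno bridge, and a regiodefined enolate that is methylated once, on the α face.

5 from 4: the C5–C6 bond, by vinyl addition to the bridge ketone from the etheno-bridge side.

4 from 2, 2 from 1: the C1–C10 bond (intramolecular alkylation of the extended dienolate at its α-carbon) and the C–Cl bond. All ten carbons and the single stereocentre of 1 are kept; its ring is later cut at C1–C6 by the key step.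

## Other disconnections considered

Alternative 1: cut C3–C8 and C9–C10 by an intramolecular Diels–Alder reaction of the acyclic (E,E)-diene/(E)-enal A1, which would give the octalin aldehyde A2. This is the first plan that comes to mind. The target configuration (H3 cis to H8, C11 trans to C7) corresponds to the transition state with the tether endo and the formyl group exo. Terminally activated 1,7,9-decatrienes prefer the formyl-endo, trans-fused mode, and Lewis acids reinforce that, so the wanted isomer of A2 would be the minor one. The exocyclic enone would still have to be built on a C10 carbonyl next to an enolizable C9.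

Alternative 2: the same two bonds by a Diels–Alder reaction of the (Z)-vinylallenyl ketone A3, which would deliver the exocyclic dienone A4 directly. A Z-diene can only give the cis fusion, which is attractive. The single available transition state, however, forms ring B with C9 axial and C2 equatorial. For the required diastereomer this places 5-Me, 6-OSi and 7-Me all axial (syn-pentane between the methyls), so the other diene face, and with it the wrong relation of C3/C8/C9 to the triad, should win. In addition, approach anti to the acyl group would give the Z enone, and a (Z)-vinylallene with a cis CH2 group is prone to a competing [1,5]-hydrogen shift.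

Alternative 3: cut C2–C3 and C8–C9 by an intermolecular Diels–Alder reaction of the ring-B enone A5 with the 2-silyloxydiene A6 to give the cis-decalone A7. The cyclic dienophile guarantees the cis fusion, and the diene would add anti to 7-Me. Against it: A5 is an enantiopure, trisubstituted cyclohexenone needing its own multistep synthesis; A7 carries a C4 carbonyl that must later be excised; the endo mode gives the C9 epimer; and C4 and the diene CH2 are extra redox burdens. The chosen plan buys all ten core carbons and the absolute configuration in one terpene and needs no carbonyl removal.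

Key step: step 4

Remark (assumption): the carbinol configuration at C10 in 18, 19 and 24 is of no consequence because C10 ends sp2, so these compounds are carried as C10 epimer mixtures; 14 and 15 are C9 epimer mixtures that converge in step 9.

## Steps

Step 1
Reactants: 1 (S)-(+)-carvone
Product: 2 (5S)-5-(3-chloroprop-1-en-2-yl)-2-methylcyclohex-2-en-1-one
Conditions: Ca(OCl)2, solid CO2, CH2Cl2/H2O, 0 °C
Reagents that add atoms: calcium hypochlorite, [Ca+2].[O-]Cl.[O-]Cl
Why: Ene-type allylic chlorination by HOCl takes place at the electron-rich 1,1-disubstituted alkene with double-bond shift, leaving the electron-poor enone alkene and the stereocentre untouched.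

Step 2
Reactants: 2 (5S)-5-(3-chloroprop-1-en-2-yl)-2-methylcyclohex-2-en-1-one
Product: 4 (1R,4R)-1-methyl-8-methylidenebicyclo[2.2.2]oct-5-en-2-one, via potassium dienolate 3 (not isolated)
Conditions: KOt-Bu, t-BuOH/THF, 0 °C to rt
Reagents that add atoms: none
Why: Reversible enolization funnels to the extended dienolate 3, and only its α-carbon can reach the allylic chloride in a six-membered closure (intramolecular enolate alkylation, SN2 and SN2′ giving the same product). The tether from the existing stereocentre allows only one configuration at the new quaternary bridgehead.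

Step 3
Reactants: 4 (1R,4R)-1-methyl-8-methylidenebicyclo[2.2.2]oct-5-en-2-one
Product: 5 (1R,2R,4R)-2-ethenyl-1-methyl-8-methylidenebicyclo[2.2.2]oct-5-en-2-ol
Conditions: CH2=CHMgBr, CeCl3, THF, −78 to 0 °C; aq NH4Cl
Reagents that add atoms: vinylmagnesium bromide, C=C[Mg]Br
Why: The organocerium reagent adds 1,2 without enolizing the hindered bridge ketone. It approaches from the etheno-bridge face (the vinylic CH lies in the bridge plane, whereas a hydrogen of the CH2 bridge points at the other face), so the vinyl group ends syn to the C5=C6 bridge as the next step requires.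

Step 4
Reactants: 5 (1R,2R,4R)-2-ethenyl-1-methyl-8-methylidenebicyclo[2.2.2]oct-5-en-2-ol
Product: 8 (3αH,8αH)-1,5α-dimethyl-9-methylidene-cis-decal-1-en-6-one, via potassium alkoxide 6 (not isolated), via potassium enolate 7 (not isolated)
Conditions: KHMDS, 18-crown-6, THF, 0 °C to rt; then MeI, −78 to −20 °C
Reagents that add atoms: iodomethane, CI
Why: Deprotonation gives alkoxide 6, whose oxyanion weakens the adjacent C1–C6 bond, so the [3,3] shift through C4=C5–C6–C1–C2=C3 should run at or below room temperature; this is the anionic oxy-Cope rearrangement, and the closest known case is the conversion of 2-vinylbicyclo[2.2.2]oct-5-en-2-ols into cis-fused octalones. Ring B (C3–C8) is closed by suprafacial C3–C4 bond formation inside the six-centre array, which the bicycle holds as a boat; ring A is not closed but released when the C1–C6 bond of the former carvone ring breaks, leaving C1=C2 and the C5=C6 enolate 7. C3 is the stereocentre of the sigmatropic event: C4 can reach C3 only on the face of the etheno bridge turned towards the C6–C7 bridge, so H3 ends cis to H8 and the carvone-derived configuration of C8 is copied to C3 with no competing transition state. C5 is set in the same flask when the regiodefined enolate 7 is C-methylated on the convex α face of the folded cis-decalin, anti to ring A. The step needs the vinyl group syn to the etheno bridge (secured in step 3), sigmatropic shift rather than fragmentation of the alkoxide (favoured by the concerted, strain-releasing path), and a single C-alkylation (soft MeI, low temperature, no excess base to scramble the enolate).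

Step 5
Reactants: 8 (3αH,8αH)-1,5α-dimethyl-9-methylidene-cis-decal-1-en-6-one
Product: 10 (3αH,8αH)-1,5α,7α-trimethyl-9-methylidene-cis-decal-1-en-6-one, via lithium enolate 9 (not isolated)
Conditions: LDA, THF, −78 °C; MeI, −78 to −30 °C
Reagents that add atoms: iodomethane, CI
Why: Kinetic deprotonation takes the less substituted C7 (CH2 against CH(Me)), and the enolate is methylated on the convex α face, anti to ring A and to the C8–C9 bond (enolate alkylation under substrate control). C5 is not touched at −78 °C.

Step 6
Reactants: 10 (3αH,8αH)-1,5α,7α-trimethyl-9-methylidene-cis-decal-1-en-6-one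
Product: 11 (3αH,8αH)-1,5α,7α-trimethyl-9-methylidene-cis-decal-1-en-6β-ol
Conditions: NaBH4, MeOH/CH2Cl2, −20 to 0 °C
Reagents that add atoms: none
Why: Hydride attacks axially from the open α face (the β face is screened by ring A, whose C3–C2 bond is axial over ring B), giving the equatorial 6β-alcohol anti to both methyl groups.

Step 7
Reactants: 11 (3αH,8αH)-1,5α,7α-trimethyl-9-methylidene-cis-decal-1-en-6β-ol
Product: 12 tert-butyldimethylsilyl ether of 11
Conditions: TBSOTf, 2,6-lutidine, CH2Cl2, −78 to 0 °C
Reagents that add atoms: tert-butyldimethylsilyl trifluoromethanesulfonate, CC(C)(C)[Si](C)(C)OS(=O)(=O)C(F)(F)F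
Why: A silyl triflate is needed for the hindered secondary alcohol flanked by two methyl-bearing carbons; the ether survives every later step up to the fluoride deprotection.

Step 8
Reactants: 12 tert-butyldimethylsilyl ether of 11
Product: 14 6β-(tert-butyldimethylsilyloxy)-9-(hydroxymethyl)-1,5α,7α-trimethyl-(3αH,8αH)-cis-decal-1-ene as C9 epimers, via alkyl-9-BBN adduct 13 (not isolated)
Conditions: 9-BBN, THF, 0 °C to rt; then aq NaOH, H2O2, 0 °C
Reagents that add atoms: hydrogen peroxide, OO
Why: 9-BBN hydroborates the 1,1-disubstituted exocyclic alkene far faster than the trisubstituted C1=C2 and puts boron on C11 (anti-Markovnikov hydroboration–oxidation). The configuration at C9 is not relied on here because it is corrected in step 9.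

Step 9
Reactants: 14 6β-(tert-butyldimethylsilyloxy)-9-(hydroxymethyl)-1,5α,7α-trimethyl-(3αH,8αH)-cis-decal-1-ene as C9 epimers
Product: 16 6β-(tert-butyldimethylsilyloxy)-1,5α,7α-trimethyl-(3αH,8αH,9βH)-cis-decal-1-ene-9α-carbaldehyde, via kinetic aldehyde 15 (not isolated)
Conditions: Dess–Martin periodinane, NaHCO3, CH2Cl2, 0 °C to rt; then DBU (0.3 equiv), CH2Cl2, rt
Reagents that add atoms: none
Why: After Dess–Martin oxidation, DBU equilibrates C9 through the enolate. The epimer with the formyl group equatorial on ring A has its C9–C11 bond parallel to the C7–CH3 bond (syn-pentane, peri strain), so the equilibrium should lie far on the axial 9α-aldehyde, which is the target configuration. C10 is still CH2, so no β-elimination can compete.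

Step 10
Reactants: 16 6β-(tert-butyldimethylsilyloxy)-1,5α,7α-trimethyl-(3αH,8αH,9βH)-cis-decal-1-ene-9α-carbaldehyde
Product: 17 (2E)-3-[6β-(tert-butyldimethylsilyloxy)-1,5α,7α-trimethyl-(3αH,8αH,9βH)-cis-decal-1-en-9α-yl]-2-methylprop-2-enal
Conditions: Ph3P=C(CH3)CHO, toluene, 100 °C
Reagents that add atoms: 2-(triphenylphosphoranylidene)propanal, CC(C=O)=P(c1ccccc1)(c1ccccc1)c1ccccc1
Why: Wittig reaction with a formyl-stabilised ylide gives the E trisubstituted enal (C11=C12) under thermodynamic control of the oxaphosphetane; C9 is already in its stable configuration.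

Step 11
Reactants: 17 (2E)-3-[6β-(tert-butyldimethylsilyloxy)-1,5α,7α-trimethyl-(3αH,8αH,9βH)-cis-decal-1-en-9α-yl]-2-methylprop-2-enal
Product: 18 10-hydroxy derivative of 17 as C10 epimers
Conditions: SeO2 (cat.), t-BuOOH, CH2Cl2, rt
Reagents that add atoms: tert-butyl hydroperoxide, CC(C)(C)OO
Why: Selenium dioxide allylic hydroxylation (ene reaction, then [2,3] shift) acts on the electron-rich ring alkene and oxidises next to its more substituted carbon C1, a ring CH2 (C10) before the methyl group; the electron-poor enal alkene should not react.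

Step 12
Reactants: 18 10-hydroxy derivative of 17 as C10 epimers
Product: 19 9α-[(1E,3Z)-4-iodo-2-methylpenta-1,3-dien-1-yl]-6β-(tert-butyldimethylsilyloxy)-1,5α,7α-trimethyl-(3αH,8αH,9βH)-cis-decal-1-en-10-ol as C10 epimers
Conditions: EtPPh3I, n-BuLi, THF, rt; I2, −78 °C; NaHMDS (excess, covers the free OH), −78 °C; then 18, −78 to −20 °C
Reagents that add atoms: ethyltriphenylphosphonium iodide, CC[P+](c1ccccc1)(c1ccccc1)c1ccccc1.[I-]; iodine, II
Why: Stork–Zhao-type Wittig olefination with the α-iodo ylide gives the Z iodoalkene (iodine cis to C12), which is the geometry of C13=C14 in the target. It is run before the C10 ketone exists, so the basic ylide meets no acidic H9.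

Step 13
Reactants: 19 9α-[(1E,3Z)-4-iodo-2-methylpenta-1,3-dien-1-yl]-6β-(tert-butyldimethylsilyloxy)-1,5α,7α-trimethyl-(3αH,8αH,9βH)-cis-decal-1-en-10-ol as C10 epimers
Product: 20 9α-[(1E,3Z)-4-iodo-2-methylpenta-1,3-dien-1-yl]-6β-(tert-butyldimethylsilyloxy)-1,5α,7α-trimethyl-(3αH,8αH,9βH)-cis-decal-1-en-10-one
Conditions: Dess–Martin periodinane, NaHCO3, CH2Cl2, 0 °C
Reagents that add atoms: none
Why: Buffered Dess–Martin oxidation of the allylic alcohol gives the enone under neutral conditions; the axial C9 configuration remains the stable one because the peri strain with 7-Me persists.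

Step 14
Reactants: 20 9α-[(1E,3Z)-4-iodo-2-methylpenta-1,3-dien-1-yl]-6β-(tert-butyldimethylsilyloxy)-1,5α,7α-trimethyl-(3αH,8αH,9βH)-cis-decal-1-en-10-one; 21 tert-butyldimethyl(prop-2-yn-1-yloxy)silane
Product: 24 10-[3-(tert-butyldimethylsilyloxy)prop-1-yn-1-yl] tertiary alcohol derived from 20, via lithium acetylide 22 (not isolated), via dichlorocerium acetylide 23 (not isolated)
Conditions: 21, n-BuLi, THF, −78 °C; CeCl3, −78 °C; then 20, −78 °C; aq NH4Cl
Reagents that add atoms: none
Why: The weakly basic, oxophilic cerium acetylide adds 1,2 to the enolizable β,γ-unsaturated ketone faster than it deprotonates C9 (organocerium carbonyl addition). The configuration of the new carbinol is irrelevant because C10 becomes sp2.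

Step 15
Reactants: 24 10-[3-(tert-butyldimethylsilyloxy)prop-1-yn-1-yl] tertiary alcohol derived from 20; 25 ethyl (2E)-3-(tributylstannyl)prop-2-enoate
Product: 26 ethyl (2E,4Z,6E)-4,6-dimethylhepta-2,4,6-trienoate carrying at C7 the decalin of 24
Conditions: Pd2(dba)3 (cat.), AsPh3 (cat.), NMP, rt to 40 °C
Reagents that add atoms: none
Why: Stille coupling forms the C14–C15 bond with retention of both alkene geometries under neutral conditions, and the free tertiary alcohol is tolerated.

Step 16
Reactants: 26 ethyl (2E,4Z,6E)-4,6-dimethylhepta-2,4,6-trienoate carrying at C7 the decalin of 24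
Product: 27 the corresponding (2E,4Z,6E)-trienoic acid
Conditions: LiOH, THF/MeOH/H2O, 0 °C to rt; then 0.5 M HCl to pH 4, 0 °C
Reagents that add atoms: lithium hydroxide, [Li+].[OH-]
Why: The ester is saponified while C10 is still a carbinol, so H9 is not yet acidified by the dienone and cannot isomerise.

Step 17
Reactants: 27 the corresponding (2E,4Z,6E)-trienoic acid
Product: 28 6,20-bis(tert-butyldimethylsilyl) ether of the target
Conditions: Ph3PAuNTf2 (2 mol %), MeOH (1 equiv), toluene, rt
Reagents that add atoms: none
Why: Gold-catalysed Meyer–Schuster rearrangement: the alkyne is activated, the tertiary oxygen shifts 1,3 to C19 and the allenol tautomerises to the C10=C18–C19=O enone. The E isomer (acyl syn to C9, eclipsing the equatorial H9) should prevail because the Z isomer forces the acyl group against 1-Me; the neutral conditions leave C9 and the 13Z alkene alone.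

Step 18
Reactants: 28 6,20-bis(tert-butyldimethylsilyl) ether of the target
Product: 29 (2E,4Z,6E)-7-[(1R,2E,4aS,6S,7R,8R,8aR)-7-hydroxy-2-(3-hydroxy-2-oxopropylidene)-3,6,8-trimethyl-1,2,4a,5,6,7,8,8a-octahydronaphthalen-1-yl]-4,6-dimethylhepta-2,4,6-trienoic acid
Conditions: HF·pyridine, pyridine, THF, 0 °C to rt
Reagents that add atoms: none
Why: Buffered acidic fluoride removes both silyl ethers without the basic conditions that would epimerise or isomerise at C9.

## Compound list

1 | (S)-(+)-carvone, (5S)-2-methyl-5-(prop-1-en-2-yl)cyclohex-2-en-1-one | CC1=CC[C@@H](CC1=O)C(C)=C | starting material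
2 | (5S)-5-(3-chloroprop-1-en-2-yl)-2-methylcyclohex-2-en-1-one | CC1=CC[C@@H](CC1=O)C(=C)CCl | intermediate
3 | potassium extended dienolate of 2 | CC1=C([O-])C[C@H](C=C1)C(=C)CCl.[K+] | intermediate
4 | (1R,4R)-1-methyl-8-methylidenebicyclo[2.2.2]oct-5-en-2-one | C[C@@]12C=C[C@@H](CC1=O)C(=C)C2 | intermediate
5 | (1R,2R,4R)-2-ethenyl-1-methyl-8-methylidenebicyclo[2.2.2]oct-5-en-2-ol (vinyl syn to the C5=C6 bridge) | C[C@@]12C=C[C@@H](C[C@@]1(O)C=C)C(=C)C2 | intermediate
6 | potassium alkoxide of 5 | C[C@@]12C=C[C@@H](C[C@@]1([O-])C=C)C(=C)C2.[K+] | intermediate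
7 | potassium C5=C6 enolate of the cis-fused 1-methyl-9-methylidene-decal-1-en-6-one | CC1=C[C@H]2CC=C([O-])C[C@H]2C(=C)C1.[K+] | intermediate
8 | (3αH,8αH)-1,5α-dimethyl-9-methylidene-cis-decal-1-en-6-one | CC1=C[C@H]2C[C@H](C)C(=O)C[C@H]2C(=C)C1 | intermediate
9 | lithium C6=C7 enolate of 8 | CC1=C[C@H]2C[C@H](C)C([O-])=C[C@H]2C(=C)C1.[Li+] | intermediate
10 | (3αH,8αH)-1,5α,7α-trimethyl-9-methylidene-cis-decal-1-en-6-one | CC1=C[C@H]2C[C@H](C)C(=O)[C@H](C)[C@H]2C(=C)C1 | intermediate
11 | (3αH,8αH)-1,5α,7α-trimethyl-9-methylidene-cis-decal-1-en-6β-ol | CC1=C[C@H]2C[C@H](C)[C@@H](O)[C@H](C)[C@H]2C(=C)C1 | intermediate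
12 | tert-butyldimethylsilyl ether of 11 | CC1=C[C@H]2C[C@H](C)[C@@H](O[Si](C)(C)C(C)(C)C)[C@H](C)[C@H]2C(=C)C1 | intermediate
13 | B-alkyl-9-borabicyclo[3.3.1]nonane adduct of 12 (boron on C11, C9 epimers) | CC1=C[C@H]2C[C@H](C)[C@@H](O[Si](C)(C)C(C)(C)C)[C@H](C)[C@H]2C(CB3C4CCCC3CCC4)C1 | intermediate
14 | 6β-(tert-butyldimethylsilyloxy)-9-(hydroxymethyl)-1,5α,7α-trimethyl-(3αH,8αH)-cis-decal-1-ene, C9 epimers | CC1=C[C@H]2C[C@H](C)[C@@H](O[Si](C)(C)C(C)(C)C)[C@H](C)[C@H]2C(CO)C1 | intermediate
15 | 9-carbaldehyde as first formed, C9 epimers | CC1=C[C@H]2C[C@H](C)[C@@H](O[Si](C)(C)C(C)(C)C)[C@H](C)[C@H]2C(C=O)C1 | intermediate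
16 | 6β-(tert-butyldimethylsilyloxy)-1,5α,7α-trimethyl-(3αH,8αH,9βH)-cis-decal-1-ene-9α-carbaldehyde | CC1=C[C@H]2C[C@H](C)[C@@H](O[Si](C)(C)C(C)(C)C)[C@H](C)[C@H]2[C@H](C=O)C1 | intermediate
17 | (2E)-3-[6β-(tert-butyldimethylsilyloxy)-1,5α,7α-trimethyl-(3αH,8αH,9βH)-cis-decal-1-en-9α-yl]-2-methylprop-2-enal | CC1=C[C@H]2C[C@H](C)[C@@H](O[Si](C)(C)C(C)(C)C)[C@H](C)[C@H]2[C@H](/C=C(C)/C=O)C1 | intermediate
18 | 10-hydroxy derivative of 17, C10 epimers | CC1=C[C@H]2C[C@H](C)[C@@H](O[Si](C)(C)C(C)(C)C)[C@H](C)[C@H]2[C@H](/C=C(C)/C=O)C1O | intermediate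
19 | 9α-[(1E,3Z)-4-iodo-2-methylpenta-1,3-dien-1-yl]-6β-(tert-butyldimethylsilyloxy)-1,5α,7α-trimethyl-cis-decal-1-en-10-ol, C10 epimers | CC1=C[C@H]2C[C@H](C)[C@@H](O[Si](C)(C)C(C)(C)C)[C@H](C)[C@H]2[C@H](/C=C(C)/C=C(C)\I)C1O | intermediate
20 | 9α-[(1E,3Z)-4-iodo-2-methylpenta-1,3-dien-1-yl]-6β-(tert-butyldimethylsilyloxy)-1,5α,7α-trimethyl-cis-decal-1-en-10-one | CC1=C[C@H]2C[C@H](C)[C@@H](O[Si](C)(C)C(C)(C)C)[C@H](C)[C@H]2[C@H](/C=C(C)/C=C(C)\I)C1=O | intermediate
21 | tert-butyldimethyl(prop-2-yn-1-yloxy)silane | C#CCO[Si](C)(C)C(C)(C)C | starting material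
22 | lithium acetylide of 21 | [Li+].[C-]#CCO[Si](C)(C)C(C)(C)C | intermediate
23 | dichlorocerium acetylide of 21 | Cl[Ce](Cl)C#CCO[Si](C)(C)C(C)(C)C | intermediate
24 | tertiary propargylic alcohol: 20 with OH and 3-(tert-butyldimethylsilyloxy)prop-1-yn-1-yl on C10 | CC1=C[C@H]2C[C@H](C)[C@@H](O[Si](C)(C)C(C)(C)C)[C@H](C)[C@H]2[C@H](/C=C(C)/C=C(C)\I)C1(O)C#CCO[Si](C)(C)C(C)(C)C | intermediate
25 | ethyl (2E)-3-(tributylstannyl)prop-2-enoate | CCOC(=O)/C=C/[Sn](CCCC)(CCCC)CCCC | starting material
26 | ethyl (2E,4Z,6E)-trienoate with C10 propargylic carbinol | CC1=C[C@H]2C[C@H](C)[C@@H](O[Si](C)(C)C(C)(C)C)[C@H](C)[C@H]2[C@H](/C=C(C)/C=C(C)\C=C\C(=O)OCC)C1(O)C#CCO[Si](C)(C)C(C)(C)C | intermediate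
27 | (2E,4Z,6E)-trienoic acid with C10 propargylic carbinol | CC1=C[C@H]2C[C@H](C)[C@@H](O[Si](C)(C)C(C)(C)C)[C@H](C)[C@H]2[C@H](/C=C(C)/C=C(C)\C=C\C(=O)O)C1(O)C#CCO[Si](C)(C)C(C)(C)C | intermediate
28 | 6,20-bis(tert-butyldimethylsilyl) ether of the target | CC1=C[C@H]2C[C@H](C)[C@@H](O[Si](C)(C)C(C)(C)C)[C@H](C)[C@H]2[C@H](/C=C(C)/C=C(C)\C=C\C(=O)O)/C1=C\C(=O)CO[Si](C)(C)C(C)(C)C | intermediate
29 | CNP0219601.2, (2E,4Z,6E)-7-[(1R,2E,4aS,6S,7R,8R,8aR)-7-hydroxy-2-(3-hydroxy-2-oxopropylidene)-3,6,8-trimethyl-1,2,4a,5,6,7,8,8a-octahydronaphthalen-1-yl]-4,6-dimethylhepta-2,4,6-trienoic acid | CC1=C[C@H]2C[C@H](C)[C@@H](O)[C@H](C)[C@H]2[C@H](/C=C(C)/C=C(C)\C=C\C(=O)O)/C1=C\C(=O)CO | target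

## Step count and least certain steps

Total step count: 18. Longest linear sequence: 18 steps from 1 (21 and 25 are purchased and enter in steps 14 and 15).

Step 4 (key step). Most likely failure: the alkoxide fragments (cleavage to an enone and an allyl-type anion, or a formal 1,3-shift) instead of rearranging. Alternatively the potassium enolate is methylated on oxygen or more than once, because proton exchange with the product ketone sets in before all of the enolate has been trapped. A low ratio in step 3 would also starve this step, since only the carbinol with vinyl syn to the etheno bridge can rearrange. Fallback, from 5 back to 8: 5 is silylated (TMS-imidazole) to the trimethylsilyl ether F1, which is heated (about 200 °C, base-washed sealed tube) in a neutral siloxy-Cope rearrangement to the regiodefined trimethylsilyl enol ether F2. MeLi in THF then cleaves F2 to the lithium enolate F3, a less basic and more tightly paired enolate, which is methylated with MeI on the α face to give 8.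

Step 11. Most likely failure: loss of regiocontrol in the allylic oxidation (attack on the C1 methyl group, or over-oxidation to the enone before step 12), since the preference for the ring CH2 over CH3 is a tendency and not a rule. Fallback, from 12 back to 18: C10 is oxygenated while it is still doubly allylic. SeO2/t-BuOOH on 12 gives the 10-hydroxy diene F4 and TESCl/imidazole its triethylsilyl ether F5. 9-BBN then H2O2 gives the primary alcohol F6; Dess–Martin oxidation with brief amine equilibration gives the 9α-aldehyde F7; the Wittig reaction of step 10 gives the enal F8; and PPTS in MeOH removes the triethylsilyl group to give 18. The price is a β-silyloxy aldehyde at F7, which must be equilibrated gently.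

Step 14. Most likely failure: deprotonation of 20 at C9 (α to the ketone and allylic to the iodo-diene) instead of addition, with return of starting material or migration of C11=C12 into conjugation. Fallback, from 20 back to 28: the C18–C20 unit is attached without any basic carbanion. A TiCl4-mediated Mukaiyama aldol addition of the trimethylsilyl enol ether of 1-(tert-butyldimethylsilyloxy)propan-2-one to 20 gives the β-hydroxy ketone F9. Dehydration with the Burgess reagent gives the dienone iodide F10. Stille coupling of F10 with (2E)-3-(tributylstannyl)prop-2-enoic acid (the free acid, so that no hydrolysis is needed on the dienone) gives 28.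

Step 17. Most likely failure: ionisation of the tertiary, allylic and propargylic carbinol followed by loss of H9 (Rupe-type dehydration to a conjugated enyne), or incomplete equilibration of the C10=C18 geometry. Fallback, from 24 back to 28: the oxygen is moved by an oxidative allylic transposition instead. Red-Al reduces the propargylic alcohol 24 (hydroxyl-directed trans-hydroalumination) to the (E)-allylic tertiary alcohol F11. Stille coupling with 25 gives the ester F12 and LiOH gives the acid F13. An oxoammonium salt (4-acetamido-TEMPO tetrafluoroborate) then effects the Babler–Dauben-type 1,3-transposition with oxidation to give 28.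

## Further compounds

F1 | step 4 | trimethylsilyl ether of 5 | C[C@@]12C=C[C@@H](C[C@@]1(O[Si](C)(C)C)C=C)C(=C)C2
F2 | step 4 | C5=C6 trimethylsilyl enol ether of cis-fused 1-methyl-9-methylidene-decal-1-en-6-one | CC1=C[C@H]2CC=C(O[Si](C)(C)C)C[C@H]2C(=C)C1
F3 | step 4 | lithium C5=C6 enolate (lithium counterpart of 7) | CC1=C[C@H]2CC=C([O-])C[C@H]2C(=C)C1.[Li+]
F4 | step 11 | 10-hydroxy derivative of 12, C10 epimers | CC1=C[C@H]2C[C@H](C)[C@@H](O[Si](C)(C)C(C)(C)C)[C@H](C)[C@H]2C(=C)C1O
F5 | step 11 | 10-O-triethylsilyl ether of F4 | CC1=C[C@H]2C[C@H](C)[C@@H](O[Si](C)(C)C(C)(C)C)[C@H](C)[C@H]2C(=C)C1O[Si](CC)(CC)CC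
F6 | step 11 | 9-(hydroxymethyl) compound from F5, C9 epimers | CC1=C[C@H]2C[C@H](C)[C@@H](O[Si](C)(C)C(C)(C)C)[C@H](C)[C@H]2C(CO)C1O[Si](CC)(CC)CC
F7 | step 11 | 9α-carbaldehyde with 10-O-triethylsilyl group | CC1=C[C@H]2C[C@H](C)[C@@H](O[Si](C)(C)C(C)(C)C)[C@H](C)[C@H]2[C@H](C=O)C1O[Si](CC)(CC)CC
F8 | step 11 | 10-O-triethylsilyl ether of 18 | CC1=C[C@H]2C[C@H](C)[C@@H](O[Si](C)(C)C(C)(C)C)[C@H](C)[C@H]2[C@H](/C=C(C)/C=O)C1O[Si](CC)(CC)CC
F9 | step 14 | β-hydroxy ketone from aldol addition to 20 (C10 carbinol carrying CH2C(=O)CH2OTBS) | CC1=C[C@H]2C[C@H](C)[C@@H](O[Si](C)(C)C(C)(C)C)[C@H](C)[C@H]2[C@H](/C=C(C)/C=C(C)\I)C1(O)CC(=O)CO[Si](C)(C)C(C)(C)C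
F10 | step 14 | (10E)-dienone carrying the (1E,3Z)-iodo-diene on C9 | CC1=C[C@H]2C[C@H](C)[C@@H](O[Si](C)(C)C(C)(C)C)[C@H](C)[C@H]2[C@H](/C=C(C)/C=C(C)\I)/C1=C\C(=O)CO[Si](C)(C)C(C)(C)C
F11 | step 17 | (E)-allylic tertiary alcohol from reduction of 24 | CC1=C[C@H]2C[C@H](C)[C@@H](O[Si](C)(C)C(C)(C)C)[C@H](C)[C@H]2[C@H](/C=C(C)/C=C(C)\I)C1(O)/C=C/CO[Si](C)(C)C(C)(C)C
F12 | step 17 | ethyl trienoate with C10 (E)-allylic carbinol | CC1=C[C@H]2C[C@H](C)[C@@H](O[Si](C)(C)C(C)(C)C)[C@H](C)[C@H]2[C@H](/C=C(C)/C=C(C)\C=C\C(=O)OCC)C1(O)/C=C/CO[Si](C)(C)C(C)(C)C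
F13 | step 17 | trienoic acid with C10 (E)-allylic carbinol | CC1=C[C@H]2C[C@H](C)[C@@H](O[Si](C)(C)C(C)(C)C)[C@H](C)[C@H]2[C@H](/C=C(C)/C=C(C)\C=C\C(=O)O)C1(O)/C=C/CO[Si](C)(C)C(C)(C)C
A1 | alternative 1 | acyclic (2E,8E,10E)-trienal with silyl ether at C6 and silyloxy group on C10 | O=C/C=C/[C@@H](C)[C@H](O[Si](C)(C)C(C)(C)C)[C@@H](C)C/C=C/C(C)=C/O[Si](C)(C)C(C)(C)C
A2 | alternative 1 | cis-fused octalin 9α-carbaldehyde with 10-silyloxy group (required cycloadduct) | CC1=C[C@H]2C[C@H](C)[C@@H](O[Si](C)(C)C(C)(C)C)[C@H](C)[C@H]2[C@H](C=O)C1O[Si](C)(C)C(C)(C)C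
A3 | alternative 2 | (Z)-vinylallenyl ketone with (E)-enal dienophile, allene axis undefined | O=C/C=C/[C@@H](C)[C@H](O[Si](C)(C)C(C)(C)C)[C@@H](C)C/C=C\C(C)=C=CC(=O)CO[Si](C)(C)C(C)(C)C
A4 | alternative 2 | exocyclic dienone 9α-carbaldehyde (required cycloadduct) | CC1=C[C@H]2C[C@H](C)[C@@H](O[Si](C)(C)C(C)(C)C)[C@H](C)[C@H]2[C@H](C=O)/C1=C\C(=O)CO[Si](C)(C)C(C)(C)C
A5 | alternative 3 | 5-(tert-butyldimethylsilyloxy)-4,6-dimethylcyclohex-2-en-1-one with the C5, C6, C7 configurations of the target | O=C1C=C[C@@H](C)[C@H](O[Si](C)(C)C(C)(C)C)[C@H]1C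
A6 | alternative 3 | (Z)-5-(benzyloxy)-2-methyl-3-(tert-butyldimethylsilyloxy)penta-1,3-diene | C=C(C)/C(O[Si](C)(C)C(C)(C)C)=C/COCc1ccccc1
A7 | alternative 3 | endo cycloadduct: cis-decalin-4-one with silyl enol ether at C10 and 9β-benzyloxymethyl group | CC1=C(O[Si](C)(C)C(C)(C)C)[C@H](COCc3ccccc3)[C@@H]2[C@@H](C)[C@H](O[Si](C)(C)C(C)(C)C)[C@@H](C)C(=O)[C@@H]2C1
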